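The runs stem from a simulated flask from invented constants, and the scatter is random.

The west flask, closed and stirred, has been read for J and L up to 90.0 s, but Z has not been read at all. You must decide what the next charge of this flask should measure.

| flask | Q | remark | time |
|---|---|---|---|
| west | 0.050 M | the very flask that is asked about, followed so far |  |
| flask | 0.050 M |  | 3.0 min |

west run (percent of the Q charged)

| time / s | J / % | L / % |
|---|---|---|
| 10.0 | 2.8 | 18.3 |
| 15.0 | 4.4 | 25.8 |
| 25.0 | 4.1 | 35.5 |
| 40.0 | 4.7 | 45.7 |
| 50.0 | 5.7 | 48.6 |
| 80.0 | 3.6 | 56.6 |
| 90.0 | 3.4 | 56.6 |

(each reading ± 0.5 percentage points)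

1. J present at 3.0 min, in percent of the Q charged
2. L present at 3.0 min, in percent of the Q charged
3. Z present at 3.0 min, in percent of the Q charged

- in percentages every species weighs as the Q in it: one Z counts as two
- a reading or a percentage of J counts all its forms, free or not

Start from the large unknown and treat J as a small correction to it. Call the unread remainder, the gap in the mass balance, what the charge holds beyond the J and L read:

remainder at 90.0 s = 100 % − J − L = 40.0 %

From the reading at 80.0 s it moved by 0.2 percentage points, less than the scatter of 0.5 points on one reading. L read 56.6 % at both times, while J has fallen from its reading of 5.7 % at 50.0 s.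

My own reckoning for 3.0 min is therefore J near 2 per cent, L close to its last reading, and the remainder still near 40.0 %. That remainder is a ceiling on Z, not a value for it, since it also holds any Q left and anything formed that goes unread. The readings hold neither Q nor Z, so they do not split the remainder. Charge the next west flask unchanged, then, and add readings of Q and Z at 3.0 min.

The forecast gives J 1.5 %, L 60 % and Z 38.5 %, on the ground that “Z is never measured, so it comes from the mass balance”.

The west flask gives J 2.08 %, L 59.5 % and Z 8.57 % at 3.0 min.

    Q ⇌ J (K = 0.0650, k = 0.210 min⁻¹)
    Q ⇌ E (K = 1.30, k = 0.240 min⁻¹)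
    Q ⇌ L (K = 3.90, k = 1.40 min⁻¹)
    2 Q → Z (k = 2.70 L mol⁻¹ min⁻¹)
    Q + J ⇌ D, settled at all times (K = 110 L mol⁻¹)

Q is not used up in the west flask: 15 % of the charge is still Q at that time. The unread remainder there is 38.5 %, and Z is about a quarter of it. In the neighbour flask charged with 0.085 M of Q and read at the same time, the remainder is 41.8 %, and Z stands at 13.3 %.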